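**Strategy**

The flavone is cut at O1–C2 of ring C, back to an aryl alkynyl ketone. In ring A, C4a is flanked by C5–OMe and C8a–O1, so a symmetric pentamethoxyphenyl ketone already holds O1 as one of two equivalent ortho methoxy oxygens, and C3 must carry a heteroatom. Iodine monochloride therefore closes the pyranone in a single operation: either ortho oxygen adds to the activated alkyne, its methyl is lost, and iodine lands on C3 as the handle for the 3-methoxy group. The precursor is ynone 15, made from pentamethoxybenzaldehyde and a 3,5-bis(benzyloxy)-4-methoxyphenylacetylene; benzyl ethers mask the two ring B phenols until a final hydrogenolysis.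

Key step: step 9

Assumption: 1,2,3,4-tetramethoxybenzene, 3,5-dihydroxy-4-methoxybenzoic acid and dimethyl (1-diazo-2-oxopropyl)phosphonate are taken as purchased; the carbinol centre of 14 is formed as a racemate and is erased in step 8, so no stereochemistry has to be controlled.

**Route**

Step 1
Reactants: 1 1,2,3,4-tetramethoxybenzene
Product: 4 2,3,4,5-tetramethoxyphenol, via 2,3,4,5-tetramethoxyphenyllithium 2 (not isolated), via dimethyl (2,3,4,5-tetramethoxyphenyl)boronate 3 (not isolated)
Conditions: n-BuLi, TMEDA, THF, 0 °C; B(OMe)3, −78 °C to rt; AcOH, 30% H2O2, 0 °C to rt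
Reagents that add atoms: hydrogen peroxide, OO
Why: Directed ortho-lithiation at one of the two equivalent C–H positions next to a methoxy group, trapping as the borate and peroxide-induced aryl migration from boron to oxygen (boronate oxidation) is the standard aryllithium-to-phenol hydroxylation, and the acidic medium should limit further oxidation of the electron-rich phenol.

Step 2
Reactants: 4 2,3,4,5-tetramethoxyphenol
Product: 5 pentamethoxybenzene
Conditions: MeI, K2CO3, acetone, reflux
Reagents that add atoms: iodomethane, CI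
Why: Williamson O-methylation of a phenoxide should proceed cleanly because the phenol is the only acidic site.

Step 3
Reactants: 5 pentamethoxybenzene
Product: 7 2,3,4,5,6-pentamethoxybenzaldehyde, via pentamethoxyphenyllithium 6 (not isolated)
Conditions: n-BuLi, TMEDA, THF, 0 °C; DMF, −78 °C to rt; then H2O
Reagents that add atoms: N,N-dimethylformamide, CN(C)C=O
Why: The single ring C–H of 5 lies between two methoxy groups and should undergo directed ortho-lithiation readily, and formylation of the aryllithium with DMF gives the aldehyde on hydrolysis of the hemiaminal salt.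

Step 4
Reactants: 8 3,5-dihydroxy-4-methoxybenzoic acid
Product: 9 benzyl 3,5-bis(benzyloxy)-4-methoxybenzoate
Conditions: BnBr (3.3 equiv), K2CO3, DMF, 60 °C
Reagents that add atoms: benzyl bromide, BrCc1ccccc1
Why: Williamson alkylation of both phenoxides and of the carboxylate in one pot installs benzyl ethers that tolerate organolithium and Grignard reagents, MnO2 and ICl, and that are removed under neutral conditions at the end.

Step 5
Reactants: 9 benzyl 3,5-bis(benzyloxy)-4-methoxybenzoate
Product: 10 [3,5-bis(benzyloxy)-4-methoxyphenyl]methanol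
Conditions: LiAlH4, THF, 0 °C to rt; Fieser work-up
Reagents that add atoms: none
Why: Hydride reduction of the ester to the primary benzylic alcohol leaves the aryl benzyl and methyl ethers untouched.

Step 6
Reactants: 10 [3,5-bis(benzyloxy)-4-methoxyphenyl]methanol
Product: 12 1,3-bis(benzyloxy)-5-ethynyl-2-methoxybenzene, via 3,5-bis(benzyloxy)-4-methoxybenzaldehyde 11 (not isolated)
Conditions: activated MnO2, THF, rt; then MeOH, K2CO3, dimethyl (1-diazo-2-oxopropyl)phosphonate, rt
Reagents that add atoms: dimethyl (1-diazo-2-oxopropyl)phosphonate, CC(=O)C(=[N+]=[N-])P(=O)(OC)OC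
Why: Tandem MnO2 oxidation of the benzylic alcohol and Ohira–Bestmann (Seyferth–Gilbert) homologation of the aldehyde in the same flask is an established one-pot route from activated alcohols to terminal alkynes and uses only mild base.

Step 7
Reactants: 12 1,3-bis(benzyloxy)-5-ethynyl-2-methoxybenzene; 7 2,3,4,5,6-pentamethoxybenzaldehyde
Product: 14 3-[3,5-bis(benzyloxy)-4-methoxyphenyl]-1-(2,3,4,5,6-pentamethoxyphenyl)prop-2-yn-1-ol (racemic), via lithium acetylide 13 (not isolated)
Conditions: n-BuLi, THF, −78 °C; then 7, −78 to 0 °C; then H2O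
Reagents that add atoms: none
Why: 1,2-Addition of a lithium acetylide to an aromatic aldehyde is reliable even with two ortho substituents, and the carbinol centre is formed without control as a racemate because it is oxidised away in step 8.

Step 8
Reactants: 14 3-[3,5-bis(benzyloxy)-4-methoxyphenyl]-1-(2,3,4,5,6-pentamethoxyphenyl)prop-2-yn-1-ol
Product: 15 3-[3,5-bis(benzyloxy)-4-methoxyphenyl]-1-(2,3,4,5,6-pentamethoxyphenyl)prop-2-yn-1-one
Conditions: activated MnO2, CH2Cl2, rt
Reagents that add atoms: none
Why: The alcohol is both benzylic and propargylic, so neutral MnO2 oxidation should give the ynone without acid that could ionise the electron-rich carbinol.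

Step 9
Reactants: 15 3-[3,5-bis(benzyloxy)-4-methoxyphenyl]-1-(2,3,4,5,6-pentamethoxyphenyl)prop-2-yn-1-one
Product: 16 3',5'-bis(benzyloxy)-3-iodo-5,6,7,8,4'-pentamethoxyflavone
Conditions: ICl (1.2 equiv), CH2Cl2, −78 °C; aq Na2S2O3 quench
Reagents that add atoms: iodine monochloride, ClI
Why: ICl adds an iodonium to the alkyne of 15 and one of the two equivalent ortho methoxy oxygens of ring A attacks the aryl-bearing alkyne carbon anti to iodine, so that O1–C2 and C3–I form together and ring C (the pyranone) closes in a 6-endo-dig mode. The O-methyloxonium ion so formed is dealkylated by chloride in an SN2 step, which releases chloromethane and makes the closure irreversible. The closest known reaction type is the ICl-induced cyclization of 2-methoxyaryl alkynyl ketones to 3-iodochromones. No stereocentre is created. The step needs 6-endo rather than 5-exo closure, secured by the ketone, which polarises the activated alkyne so that the carbon remote from C=O and stabilised by ring B is the electrophilic one, and it needs no choice between the ortho oxygens because the pentamethoxyphenyl group is symmetric. It also needs iodination of the alkyne in preference to the arenes, secured by the fully substituted ring A, the acceptor-substituted ring B (ynone, then chromone), the low temperature and only a slight excess of ICl.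

Step 10
Reactants: 16 3',5'-bis(benzyloxy)-3-iodo-5,6,7,8,4'-pentamethoxyflavone
Product: 19 3',5'-bis(benzyloxy)-3-hydroxy-5,6,7,8,4'-pentamethoxyflavone, via C3-magnesiated flavone 17 (not isolated), via C3 dimethyl boronate 18 (not isolated)
Conditions: iPrMgCl·LiCl (1.1 equiv), THF, −78 to −40 °C; B(OMe)3, −78 to 0 °C; AcOH, 30% H2O2, 0 °C to rt
Reagents that add atoms: hydrogen peroxide, OO
Why: Iodine–magnesium exchange of the electron-poor vinylic iodide is fast at low temperature, C3-metalated flavones are known to persist at −78 °C and to be trapped by trimethyl borate, and boronate oxidation then delivers the flavonol without exposing the iodochromone to a nucleophilic alkoxide.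

Step 11
Reactants: 19 3',5'-bis(benzyloxy)-3-hydroxy-5,6,7,8,4'-pentamethoxyflavone
Product: 20 3',5'-bis(benzyloxy)-3,5,6,7,8,4'-hexamethoxyflavone
Conditions: MeI, K2CO3, DMF, rt
Reagents that add atoms: iodomethane, CI
Why: Williamson O-methylation of the acidic enolic 3-hydroxyl is routine for flavonols and no other hydroxyl is free.

Step 12
Reactants: 20 3',5'-bis(benzyloxy)-3,5,6,7,8,4'-hexamethoxyflavone
Product: 21 3',5'-dihydroxy-3,5,6,7,8,4'-hexamethoxyflavone
Conditions: H2 (1 atm), 10% Pd/C, EtOAc–MeOH, rt
Reagents that add atoms: none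
Why: Catalytic hydrogenolysis cleaves the two benzyl ethers under neutral conditions, while the aryl methyl ethers are inert and the tetrasubstituted, fully conjugated C2=C3 bond of the chromone should resist hydrogenation at ambient pressure.

**Compound list**

1 | 1,2,3,4-tetramethoxybenzene | COc1ccc(OC)c(OC)c1OC | starting material
2 | 2,3,4,5-tetramethoxyphenyllithium | [Li]c1cc(OC)c(OC)c(OC)c1OC | intermediate
3 | dimethyl (2,3,4,5-tetramethoxyphenyl)boronate | COB(OC)c1cc(OC)c(OC)c(OC)c1OC | intermediate
4 | 2,3,4,5-tetramethoxyphenol | COc1cc(O)c(OC)c(OC)c1OC | intermediate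
5 | pentamethoxybenzene | COc1cc(OC)c(OC)c(OC)c1OC | intermediate
6 | pentamethoxyphenyllithium | [Li]c1c(OC)c(OC)c(OC)c(OC)c1OC | intermediate
7 | 2,3,4,5,6-pentamethoxybenzaldehyde | COc1c(OC)c(OC)c(C=O)c(OC)c1OC | intermediate
8 | 3,5-dihydroxy-4-methoxybenzoic acid | COc1c(O)cc(C(=O)O)cc1O | starting material
9 | benzyl 3,5-bis(benzyloxy)-4-methoxybenzoate | COc1c(OCc2ccccc2)cc(C(=O)OCc2ccccc2)cc1OCc1ccccc1 | intermediate
10 | [3,5-bis(benzyloxy)-4-methoxyphenyl]methanol | COc1c(OCc2ccccc2)cc(CO)cc1OCc1ccccc1 | intermediate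
11 | 3,5-bis(benzyloxy)-4-methoxybenzaldehyde | COc1c(OCc2ccccc2)cc(C=O)cc1OCc1ccccc1 | intermediate
12 | 1,3-bis(benzyloxy)-5-ethynyl-2-methoxybenzene | COc1c(OCc2ccccc2)cc(C#C)cc1OCc1ccccc1 | intermediate
13 | lithium [3,5-bis(benzyloxy)-4-methoxyphenyl]acetylide | COc1c(OCc2ccccc2)cc(C#C[Li])cc1OCc1ccccc1 | intermediate
14 | 3-[3,5-bis(benzyloxy)-4-methoxyphenyl]-1-(2,3,4,5,6-pentamethoxyphenyl)prop-2-yn-1-ol (racemic) | COc1c(OC)c(OC)c(C(O)C#Cc2cc(OCc3ccccc3)c(OC)c(OCc3ccccc3)c2)c(OC)c1OC | intermediate
15 | 3-[3,5-bis(benzyloxy)-4-methoxyphenyl]-1-(2,3,4,5,6-pentamethoxyphenyl)prop-2-yn-1-one | COc1c(OC)c(OC)c(C(=O)C#Cc2cc(OCc3ccccc3)c(OC)c(OCc3ccccc3)c2)c(OC)c1OC | intermediate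
16 | 3',5'-bis(benzyloxy)-3-iodo-5,6,7,8,4'-pentamethoxyflavone | COc1c(OCc2ccccc2)cc(-c2oc3c(OC)c(OC)c(OC)c(OC)c3c(=O)c2I)cc1OCc1ccccc1 | intermediate
17 | 3',5'-bis(benzyloxy)-3-(chloromagnesio)-5,6,7,8,4'-pentamethoxyflavone | COc1c(OCc2ccccc2)cc(-c2oc3c(OC)c(OC)c(OC)c(OC)c3c(=O)c2[Mg]Cl)cc1OCc1ccccc1 | intermediate
18 | dimethyl [3',5'-bis(benzyloxy)-5,6,7,8,4'-pentamethoxyflavon-3-yl]boronate | COc1c(OCc2ccccc2)cc(-c2oc3c(OC)c(OC)c(OC)c(OC)c3c(=O)c2B(OC)OC)cc1OCc1ccccc1 | intermediate
19 | 3',5'-bis(benzyloxy)-3-hydroxy-5,6,7,8,4'-pentamethoxyflavone | COc1c(OCc2ccccc2)cc(-c2oc3c(OC)c(OC)c(OC)c(OC)c3c(=O)c2O)cc1OCc1ccccc1 | intermediate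
20 | 3',5'-bis(benzyloxy)-3,5,6,7,8,4'-hexamethoxyflavone | COc1c(OCc2ccccc2)cc(-c2oc3c(OC)c(OC)c(OC)c(OC)c3c(=O)c2OC)cc1OCc1ccccc1 | intermediate
21 | 3',5'-dihydroxy-3,5,6,7,8,4'-hexamethoxyflavone | COc1c(O)cc(-c2oc3c(OC)c(OC)c(OC)c(OC)c3c(=O)c2OC)cc1O | target

**Step count**

Total step count: 12.
Longest linear sequence: 9 steps (8 to 21 through steps 4 to 12; the ring A branch, steps 1 to 3 and 7 to 12, is equally long).

**Steps most likely to fail**

Step 9. The iodonium may be consumed by electrophilic iodination of ring B at C2'/C6', closure may leak into the 5-exo mode, or the oxonium ion may not be dealkylated cleanly. The fallback builds the pyranone by the chalcone route. It sets out from phenol 4 and aldehyde 11 (isolated by stopping step 6 after the MnO2 oxidation) and comes back to the route at flavonol 19.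
- Friedel–Crafts C-acetylation of 4 at its only free ring position (AcOH, BF3·OEt2, 80 °C) would give 1-(2-hydroxy-3,4,5,6-tetramethoxyphenyl)ethanone F1.
- Claisen–Schmidt condensation of this ketone with 11 (KOH, EtOH, rt) would give (E)-3-[3,5-bis(benzyloxy)-4-methoxyphenyl]-1-(2-hydroxy-3,4,5,6-tetramethoxyphenyl)prop-2-en-1-one F2.
- Oxidative cyclization (catalytic I2, DMSO, 120 °C) would give 3',5'-bis(benzyloxy)-5,6,7,8,4'-pentamethoxyflavone F3.
- Deprotonation at C3 (LDA, THF, −78 °C) would give 3',5'-bis(benzyloxy)-3-lithio-5,6,7,8,4'-pentamethoxyflavone F4. Trapping with B(OMe)3 and oxidation with AcOH/H2O2 would then pass through boronate 18 to 19.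

Step 10. The C3-magnesiated chromone may open by β-elimination of the O1 phenoxide, the Grignard reagent may add to the C4 carbonyl, or the organometallic may be protonated so that iodine is lost without oxygenation. The fallback installs the oxygen without any C3 carbanion, by a Cu-catalysed Ullmann-type C–O coupling of the vinylic iodide with methanol (CuI, 3,4,7,8-tetramethyl-1,10-phenanthroline, Cs2CO3, MeOH–toluene, 80 °C). It sets out from 16 and comes back at 20, so that 19 and step 11 are bypassed; no compound outside the list arises (F0).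

Step 1. Ortho-metalation may stay incomplete, or the peroxide stage may oxidise the very electron-rich phenol further towards a quinone. The fallback sets out from 1 and comes back at 4. Rieche formylation of 1 (Cl2CHOMe, TiCl4, CH2Cl2, 0 °C) would give 2,3,4,5-tetramethoxybenzaldehyde F5. Baeyer–Villiger oxidation (mCPBA, CH2Cl2, rt) would give 2,3,4,5-tetramethoxyphenyl formate F6, and methanolysis (K2CO3, MeOH, rt) would release 4.

Further compounds
F1 | step 9 | 1-(2-hydroxy-3,4,5,6-tetramethoxyphenyl)ethanone | CC(=O)c1c(O)c(OC)c(OC)c(OC)c1OC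
F2 | step 9 | (E)-3-[3,5-bis(benzyloxy)-4-methoxyphenyl]-1-(2-hydroxy-3,4,5,6-tetramethoxyphenyl)prop-2-en-1-one | COc1c(OCc2ccccc2)cc(/C=C/C(=O)c2c(O)c(OC)c(OC)c(OC)c2OC)cc1OCc1ccccc1
F3 | step 9 | 3',5'-bis(benzyloxy)-5,6,7,8,4'-pentamethoxyflavone | COc1c(OCc2ccccc2)cc(-c2cc(=O)c3c(OC)c(OC)c(OC)c(OC)c3o2)cc1OCc1ccccc1
F4 | step 9 | 3',5'-bis(benzyloxy)-3-lithio-5,6,7,8,4'-pentamethoxyflavone | COc1c(OCc2ccccc2)cc(-c2oc3c(OC)c(OC)c(OC)c(OC)c3c(=O)c2[Li])cc1OCc1ccccc1
F0 | step 10 | none | none
F5 | step 1 | 2,3,4,5-tetramethoxybenzaldehyde | COc1cc(C=O)c(OC)c(OC)c1OC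
F6 | step 1 | 2,3,4,5-tetramethoxyphenyl formate | COc1cc(OC=O)c(OC)c(OC)c1OC
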